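**Retrosynthetic overview**

1. Dicitrinone G ⇐ a C2-symmetric 7,7'-methylenebis(6,8-bis-silyloxy-3,4,5-trimethylisochroman-1-one). Reducing either of its equivalent lactones to the lactol and desilylating gives the quinone methide half, so the two halves never have to be told apart.
2. Key disconnection: benzene ring A of the quinone methide half (C4a–C5–C6–C7–C8–C8a, isochromene locants) ⇐ inverse-demand Diels–Alder/CO2 extrusion. The diene is a 4-silyloxy-7,8-dihydropyrano[4,3-b]pyran-2,5-dione carrying C4a, C8a, C8 and C7, with C1/O2/C3/C4 as a fused δ-lactone and the CH2-linked lactone half on C7. The dienophile is 1-(triisopropylsiloxy)propyne (CH3–C5 and C6–O).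
3. Enabling feature: with C1 at the lactone level on C8a, ring A is the aromatized form of a coumalate-type 2-pyranone. The C1 carbonyl makes C4a the acceptor terminus, O8 makes C7 the donor terminus, and the O–C(=O) bridge between C4a and C7 leaves as CO2. Both halves of the target then share one skeleton and the same (3R,4S) centres.
4. Pyranone–arene precursor ⇐ ortho-quinone methide C-alkylation (Mannich base of the lactone half + bicyclic hydroxypyranone). Lactone half ⇐ the same pyranone + the same siloxyalkyne. Pyranone ⇐ trans-5,6-dimethyl β-keto-δ-lactone + malonyl dichloride ⇐ methyl (R)-3-hydroxybutanoate (C3 from the chiral pool, C4 by Fráter–Seebach methylation).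
5. Ring order: δ-lactone → fused 2-pyranone → benzene ring of the lactone half (step 7) → benzene ring A (step 11) → 1H-isochromene quinone methide ring by lactol dehydration (step 13).

Key step: step 11

Remark: 1-propynyllithium is taken as a commercial reagent; lithium, aluminium and ammonium salts of a numbered compound are not numbered separately; the lactol carbon of the two lactols and the bridgeheads of the two cycloadducts form as mixtures, are left undefined in the SMILES and disappear in the same or the following step; the quinone methide half is written as the 8-oxo-6-hydroxy tautomer.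

**Route**

Step 1
Reactants: 1 methyl (R)-3-hydroxybutanoate; 2 iodomethane
Product: 3 methyl (2R,3R)-3-hydroxy-2-methylbutanoate
Conditions: LiN(iPr)2 (2.2 equiv), THF, −50 → −20 °C; then MeI, DMPU, −78 → 0 °C
Reagents that add atoms: iodomethane (2), CI
Why: Fráter–Seebach alkylation, in which the lithium-chelated alkoxide-enolate dianion of 1 should be methylated on the face anti to the C3 methyl group, setting the new C2 centre (R) of the anti (2R,3R) ester, the later C4/C3 pair of both halves.

Step 2
Reactants: 3 methyl (2R,3R)-3-hydroxy-2-methylbutanoate; 4 tert-butyl acetate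
Product: 5 tert-butyl (4R,5R)-5-hydroxy-4-methyl-3-oxohexanoate
Conditions: LiN(iPr)2 (3.5 equiv), tert-butyl acetate (3.5 equiv), THF, −78 °C; then 3, −78 → −30 °C; aqueous work-up
Reagents that add atoms: tert-butyl acetate (4), CC(=O)OC(C)(C)C
Why: Crossed Claisen condensation of the lithium enolate of tert-butyl acetate with an unprotected β-hydroxy ester (excess enolate takes up the OH and the acidic CH2 of the product), in which the α-centre next to the alkoxide is not deprotonated and should keep its configuration.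

Step 3
Reactants: 5 tert-butyl (4R,5R)-5-hydroxy-4-methyl-3-oxohexanoate
Product: 6 (5R,6R)-5,6-dimethyloxane-2,4-dione
Conditions: CF3CO2H, CH2Cl2, 0 → 23 °C
Reagents that add atoms: none
Why: Acid-mediated loss of the tert-butyl group and lactonization of the δ-hydroxy-β-keto ester (the standard route to 6-substituted oxane-2,4-diones) should close the δ-lactone ring, and the trans-5,6-dimethyl arrangement formed is also the more stable one, so the α-centre is not at risk.

Step 4
Reactants: 6 (5R,6R)-5,6-dimethyloxane-2,4-dione; 7 malonyl dichloride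
Product: 8 (7R,8R)-4-hydroxy-7,8-dimethyl-7,8-dihydro-2H,5H-pyrano[4,3-b]pyran-2,5-dione
Conditions: malonyl dichloride (1.1 equiv), CH2Cl2, 40 °C
Reagents that add atoms: malonyl dichloride (7), O=C(Cl)CC(=O)Cl
Why: Malonyl dichloride C,O-bisacylation of a cyclic 1,3-dicarbonyl compound (the [3+3] annulation known for 4-hydroxy-6-methyl-2-pyranone and cyclohexane-1,3-diones) should fuse the 4-hydroxy-2-pyranone ring onto C3 and the C4 enol oxygen of 6 under acidic conditions that do not enolize C5.

Step 5
Reactants: 9 1-propynyllithium; 10 tert-butyl hydroperoxide; 11 triisopropylsilyl trifluoromethanesulfonate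
Product: 13 triisopropyl(prop-1-yn-1-yloxy)silane, via lithium propynolate 12 (not isolated)
Conditions: tBuOOH, LiN(SiMe3)2, THF, −78 °C; then 9, −78 → 0 °C; then iPr3SiOTf, −78 → 0 °C
Reagents that add atoms: tert-butyl hydroperoxide (10), CC(C)(C)OO; triisopropylsilyl trifluoromethanesulfonate (11), CC(C)[Si](C(C)C)(C(C)C)OS(=O)(=O)C(F)(F)F
Why: Julia oxidation of a lithium acetylide by lithium tert-butyl peroxide gives the ynolate, which the bulky silyl triflate should trap on oxygen to give the isolable triisopropylsiloxyalkyne.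

Step 6
Reactants: 8 (7R,8R)-4-hydroxy-7,8-dimethyl-7,8-dihydro-2H,5H-pyrano[4,3-b]pyran-2,5-dione; 11 triisopropylsilyl trifluoromethanesulfonate
Product: 14 (7R,8R)-7,8-dimethyl-4-[(triisopropylsilyl)oxy]-7,8-dihydro-2H,5H-pyrano[4,3-b]pyran-2,5-dione
Conditions: iPr3SiOTf (1.1 equiv), Et3N, CH2Cl2, −78 → 0 °C
Reagents that add atoms: triisopropylsilyl trifluoromethanesulfonate (11), CC(C)[Si](C(C)C)(C(C)C)OS(=O)(=O)C(F)(F)F
Why: O-Silylation of the vinylogous-acid 4-OH (thermodynamically on O-4) removes the proton that would destroy the siloxyalkyne and keeps the 2-pyranone diene.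

Step 7
Reactants: 14 (7R,8R)-7,8-dimethyl-4-[(triisopropylsilyl)oxy]-7,8-dihydro-2H,5H-pyrano[4,3-b]pyran-2,5-dione; 13 triisopropyl(prop-1-yn-1-yloxy)silane
Product: 17 (3R,4S)-6,8-dihydroxy-3,4,5-trimethylisochroman-1-one, via bridged cycloadduct 15 (not isolated), via bis-silyl ether 16 (not isolated)
Conditions: 13 (1.5 equiv), PhMe, 110 °C, sealed tube; then HF·pyridine, THF, 0 → 23 °C
Reagents that add atoms: none
Why: Inverse-demand Diels–Alder reaction of the coumalate-type 2-pyranone with the electron-rich siloxyalkyne (methyl carbon to pyranone C-8a, siloxy carbon to C-3) followed by retro-Diels–Alder loss of CO2 should give the resorcinol bis-silyl ether, which HF desilylates, the two stereocentres being carried over unchanged as (3R,4S).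

Step 8
Reactants: 17 (3R,4S)-6,8-dihydroxy-3,4,5-trimethylisochroman-1-one; 18 formaldehyde; 19 dimethylamine
Product: 20 (3R,4S)-7-[(dimethylamino)methyl]-6,8-dihydroxy-3,4,5-trimethylisochroman-1-one
Conditions: aq. CH2O (1.05 equiv), Me2NH (1.1 equiv), EtOH, 23 °C
Reagents that add atoms: formaldehyde (18), C=O; dimethylamine (19), CNC
Why: Phenolic Mannich reaction at C7, the only unsubstituted ring carbon and the position between the two hydroxyl groups.

Step 9
Reactants: 20 (3R,4S)-7-[(dimethylamino)methyl]-6,8-dihydroxy-3,4,5-trimethylisochroman-1-one; 8 (7R,8R)-4-hydroxy-7,8-dimethyl-7,8-dihydro-2H,5H-pyrano[4,3-b]pyran-2,5-dione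
Product: 22 (7R,8R)-3-{[(3R,4S)-6,8-dihydroxy-3,4,5-trimethyl-1-oxoisochroman-7-yl]methyl}-4-hydroxy-7,8-dimethyl-7,8-dihydro-2H,5H-pyrano[4,3-b]pyran-2,5-dione, via ortho-quinone methide 21 (not isolated)
Conditions: 8 (1.2 equiv), 1,4-dioxane, 100 °C, N2 stream
Reagents that add atoms: none
Why: Thermal loss of dimethylamine from the ortho-hydroxybenzylamine gives ortho-quinone methide 21, which C-3 of the 4-hydroxy-2-pyranone (a soft vinylogous-acid carbon nucleophile, like 4-hydroxycoumarins) should trap by Michael addition, forming the CH2 link.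

Step 10
Reactants: 22 (the pyranone–arene triol of step 9); 11 triisopropylsilyl trifluoromethanesulfonate
Product: 23 (7R,8R)-3-{[(3R,4S)-3,4,5-trimethyl-1-oxo-6,8-bis(triisopropylsilyloxy)isochroman-7-yl]methyl}-7,8-dimethyl-4-(triisopropylsilyloxy)-7,8-dihydro-2H,5H-pyrano[4,3-b]pyran-2,5-dione
Conditions: iPr3SiOTf (3.6 equiv), Et3N, CH2Cl2, 0 → 23 °C
Reagents that add atoms: triisopropylsilyl trifluoromethanesulfonate (11), CC(C)[Si](C(C)C)(C(C)C)OS(=O)(=O)C(F)(F)F
Why: Exhaustive O-silylation with a silyl triflate caps the acidic pyranone OH and both phenols (including the hydrogen-bonded 8-OH), so that the siloxyalkyne survives the next step and all four ether groups of the benzannulation product become identical.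

Step 11
Reactants: 23 (the tris-silyl pyranone–arene of step 10); 13 triisopropyl(prop-1-yn-1-yloxy)silane
Product: 25 7,7'-methylenebis[(3R,4S)-3,4,5-trimethyl-6,8-bis(triisopropylsilyloxy)isochroman-1-one], via bridged cycloadduct 24 (not isolated)
Conditions: 13 (3 equiv), PhMe, 120 °C, sealed tube
Reagents that add atoms: none
Why: The methyl-bearing carbon of the siloxyalkyne (its nucleophilic β-carbon) attacks pyranone C-8a of 23 (C4a of the target), the β-position of the fused lactone carbonyl C1, while the siloxy-bearing carbon closes onto pyranone C-3 (C7 of the target, the enol-ether terminus carrying the CH2 link), in a concerted but strongly asynchronous inverse-demand [4+2] cycloaddition that gives the 2-oxabicyclo[2.2.2]octadienone 24, which loses CO2 by retro-[4+2] to the benzene ring. The closest known reaction type is the Diels–Alder/retro-Diels–Alder benzannulation of 2-pyranone-5-carboxylates (coumalates) with ynamines, ketene acetals and alkoxyalkynes, together with the thermal benzannulations of triisopropylsiloxyalkynes. The one ring that closes, benzene ring A (C4a–C5–C6–C7–C8–C8a), is formed by intermolecular [4+2] cycloaddition and cycloreversion, both new bonds coming from the alkyne. No stereocentre is created in the product (the two bridgeheads of 24 become sp2 on CO2 loss), and the C3/C4 centres of both halves are spectators under the neutral thermal conditions. The step needs regioselectivity (methyl carbon to C4a, oxygenated carbon to C7), secured by the matched polarization of the push-pull alkyne and the acceptor-substituted pyranone, and chemoselectivity for the pyranone over the arene lactone, secured because only the pyranone is a diene; crowding at the fully substituted C-3 terminus is the main risk.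

Step 12
Reactants: 25 7,7'-methylenebis[(3R,4S)-3,4,5-trimethyl-6,8-bis(triisopropylsilyloxy)isochroman-1-one]
Product: 26 (3R,4S)-7-{[(3R,4S)-1-hydroxy-3,4,5-trimethyl-6,8-bis(triisopropylsilyloxy)isochroman-7-yl]methyl}-3,4,5-trimethyl-6,8-bis(triisopropylsilyloxy)isochroman-1-one
Conditions: iBu2AlH (1.1 equiv), CH2Cl2, −78 °C; aq. potassium sodium tartrate
Reagents that add atoms: none
Why: Partial reduction of an aryl δ-lactone to the lactol by iBu2AlH (the aluminium lactolate is stable at −78 °C), for which the C2 symmetry of 25 makes the two lactones equivalent, so that only the extent of reduction has to be controlled and a statistical mixture with recoverable 25 and bis-lactol is to be expected.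

Step 13
Reactants: 26 (the mono-lactol of step 12)
Product: 28 Dicitrinone G, via desilylated lactol 27 (not isolated)
Conditions: HF·pyridine, THF, 0 → 23 °C
Reagents that add atoms: none
Why: Fluoride-driven cleavage of the four aryl silyl ethers, after which the 1,6,8-trihydroxyisochroman half should lose water through the 2-benzopyrylium ion to the quinone methide (the hemiacetal dehydration that closes citrinin-type syntheses), while the lactone half and the four stereocentres are not touched.

**Compound list**

1 | methyl (R)-3-hydroxybutanoate | C[C@@H](O)CC(=O)OC | starting material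
2 | iodomethane | CI | starting material
3 | methyl (2R,3R)-3-hydroxy-2-methylbutanoate | C[C@@H](O)[C@@H](C)C(=O)OC | intermediate
4 | tert-butyl acetate | CC(=O)OC(C)(C)C | starting material
5 | tert-butyl (4R,5R)-5-hydroxy-4-methyl-3-oxohexanoate | C[C@@H](O)[C@@H](C)C(=O)CC(=O)OC(C)(C)C | intermediate
6 | (5R,6R)-5,6-dimethyloxane-2,4-dione | O=C1CC(=O)[C@H](C)[C@@H](C)O1 | intermediate
7 | malonyl dichloride | O=C(Cl)CC(=O)Cl | starting material
8 | (7R,8R)-4-hydroxy-7,8-dimethyl-7,8-dihydro-2H,5H-pyrano[4,3-b]pyran-2,5-dione | O=C1C=C(O)C2=C(O1)[C@H](C)[C@@H](C)OC2=O | intermediate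
9 | 1-propynyllithium | [Li]C#CC | starting material
10 | tert-butyl hydroperoxide | CC(C)(C)OO | starting material
11 | triisopropylsilyl trifluoromethanesulfonate | CC(C)[Si](C(C)C)(C(C)C)OS(=O)(=O)C(F)(F)F | starting material
12 | lithium prop-1-yn-1-olate | CC#C[O-].[Li+] | intermediate (not isolated)
13 | triisopropyl(prop-1-yn-1-yloxy)silane | CC#CO[Si](C(C)C)(C(C)C)C(C)C | intermediate
14 | (7R,8R)-7,8-dimethyl-4-[(triisopropylsilyl)oxy]-7,8-dihydro-2H,5H-pyrano[4,3-b]pyran-2,5-dione | O=C1C=C(O[Si](C(C)C)(C(C)C)C(C)C)C2=C(O1)[C@H](C)[C@@H](C)OC2=O | intermediate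
15 | 2-oxabicyclo[2.2.2]octa-5,7-dien-3-one cycloadduct of 14 and 13 (δ-lactone fused, both silyl ethers kept, bridgeheads undefined) | O=C1OC23C(C(=O)O[C@H](C)[C@H]2C)=C(O[Si](C(C)C)(C(C)C)C(C)C)C1C(O[Si](C(C)C)(C(C)C)C(C)C)=C3C | intermediate (not isolated)
16 | (3R,4S)-3,4,5-trimethyl-6,8-bis(triisopropylsilyloxy)isochroman-1-one | c1c(O[Si](C(C)C)(C(C)C)C(C)C)c(C)c2c(c1O[Si](C(C)C)(C(C)C)C(C)C)C(=O)O[C@H](C)[C@H]2C | intermediate (not isolated)
17 | (3R,4S)-6,8-dihydroxy-3,4,5-trimethylisochroman-1-one | c1c(O)c(C)c2c(c1O)C(=O)O[C@H](C)[C@H]2C | intermediate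
18 | formaldehyde | C=O | starting material
19 | dimethylamine | CNC | starting material
20 | (3R,4S)-7-[(dimethylamino)methyl]-6,8-dihydroxy-3,4,5-trimethylisochroman-1-one | CN(C)Cc1c(O)c(C)c2c(c1O)C(=O)O[C@H](C)[C@H]2C | intermediate
21 | (3R,4S)-8-hydroxy-3,4,5-trimethyl-7-methylidene-3,4-dihydro-1H-isochromene-1,6(7H)-dione | C=C1C(=O)C(C)=C2C(=C1O)C(=O)O[C@H](C)[C@H]2C | intermediate (not isolated)
22 | (7R,8R)-3-{[(3R,4S)-6,8-dihydroxy-3,4,5-trimethyl-1-oxoisochroman-7-yl]methyl}-4-hydroxy-7,8-dimethyl-7,8-dihydro-2H,5H-pyrano[4,3-b]pyran-2,5-dione | O=C1C(Cc3c(O)c(C)c4c(c3O)C(=O)O[C@H](C)[C@H]4C)=C(O)C2=C(O1)[C@H](C)[C@@H](C)OC2=O | intermediate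
23 | (7R,8R)-3-{[(3R,4S)-3,4,5-trimethyl-1-oxo-6,8-bis(triisopropylsilyloxy)isochroman-7-yl]methyl}-7,8-dimethyl-4-(triisopropylsilyloxy)-7,8-dihydro-2H,5H-pyrano[4,3-b]pyran-2,5-dione | O=C1C(Cc3c(O[Si](C(C)C)(C(C)C)C(C)C)c(C)c4c(c3O[Si](C(C)C)(C(C)C)C(C)C)C(=O)O[C@H](C)[C@H]4C)=C(O[Si](C(C)C)(C(C)C)C(C)C)C2=C(O1)[C@H](C)[C@@H](C)OC2=O | intermediate
24 | 2-oxabicyclo[2.2.2]octa-5,7-dien-3-one cycloadduct of 23 and 13 (bridgeheads undefined) | O=C1OC23C(C(=O)O[C@H](C)[C@H]2C)=C(O[Si](C(C)C)(C(C)C)C(C)C)C1(Cc4c(O[Si](C(C)C)(C(C)C)C(C)C)c(C)c5c(c4O[Si](C(C)C)(C(C)C)C(C)C)C(=O)O[C@H](C)[C@H]5C)C(O[Si](C(C)C)(C(C)C)C(C)C)=C3C | intermediate (not isolated)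
25 | 7,7'-methylenebis[(3R,4S)-3,4,5-trimethyl-6,8-bis(triisopropylsilyloxy)isochroman-1-one] | C(c1c(O[Si](C(C)C)(C(C)C)C(C)C)c(C)c2c(c1O[Si](C(C)C)(C(C)C)C(C)C)C(=O)O[C@H](C)[C@H]2C)c1c(O[Si](C(C)C)(C(C)C)C(C)C)c(C)c2c(c1O[Si](C(C)C)(C(C)C)C(C)C)C(=O)O[C@H](C)[C@H]2C | intermediate
26 | (3R,4S)-7-{[(3R,4S)-1-hydroxy-3,4,5-trimethyl-6,8-bis(triisopropylsilyloxy)isochroman-7-yl]methyl}-3,4,5-trimethyl-6,8-bis(triisopropylsilyloxy)isochroman-1-one (lactol carbon undefined) | C(c1c(O[Si](C(C)C)(C(C)C)C(C)C)c(C)c2c(c1O[Si](C(C)C)(C(C)C)C(C)C)C(O)O[C@H](C)[C@H]2C)c1c(O[Si](C(C)C)(C(C)C)C(C)C)c(C)c2c(c1O[Si](C(C)C)(C(C)C)C(C)C)C(=O)O[C@H](C)[C@H]2C | intermediate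
27 | (3R,4S)-6,8-dihydroxy-3,4,5-trimethyl-7-{[(3R,4S)-1,6,8-trihydroxy-3,4,5-trimethylisochroman-7-yl]methyl}isochroman-1-one (lactol carbon undefined) | C(c1c(O)c(C)c2c(c1O)C(O)O[C@H](C)[C@H]2C)c1c(O)c(C)c2c(c1O)C(=O)O[C@H](C)[C@H]2C | intermediate (not isolated)
28 | Dicitrinone G | CC1=C2C(=CO[C@H](C)[C@H]2C)C(=O)C(Cc2c(O)c(C)c3c(c2O)C(=O)O[C@H](C)[C@H]3C)=C1O | target

**Step count**

Total step count: 13 steps. Longest linear sequence: 12 steps (steps 1–4 and 6–13; step 5 is a one-step side branch).

**Steps most likely to fail**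

Step 11 (key benzannulation). The fully substituted pyranone is shielded at C-3 by the 4-silyloxy group and the bis-silyloxybenzyl group. It may cycloadd more slowly than the siloxyalkyne is lost by thermal 1,3-silyl shift to the silylketene and by oligomerization, or the labile 4-silyloxy group may be lost first. The fallback joins the halves after both benzene rings exist; it sets out from 20 and 17 and returns at 25. Mannich base 20 is heated with a second equivalent of phenol lactone 17 (1,4-dioxane, 100 °C). Ortho-quinone methide 21 is then trapped at C7 of 17, the resorcinol position between its two hydroxyl groups, in the diarylmethane-forming step of phenol–formaldehyde chemistry. This gives 7,7'-methylenebis[(3R,4S)-6,8-dihydroxy-3,4,5-trimethylisochroman-1-one] F1. Fourfold silylation (iPr3SiOTf, Et3N, CH2Cl2) then gives 25.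

Step 12 (mono-reduction). Reduction of the second lactone and incomplete conversion limit the mono-lactol to a statistical share. The carbonyl flanked by the 8-silyloxy group may also react only at temperatures at which the aluminium lactolate opens and is reduced further. The fallback reduces before the halves are joined, so that only one lactone is present; it gives up 25, sets out from 16 and 20 and returns at 28. Bis-silyl ether 16 is isolated by omitting the HF treatment in step 7 and reduced with iBu2AlH (CH2Cl2, −78 °C) to (3R,4S)-3,4,5-trimethyl-6,8-bis(triisopropylsilyloxy)isochroman-1-ol F2. HF·pyridine then gives (3R,4S)-3,4,5-trimethylisochromane-1,6,8-triol F3, which is not isolated and dehydrates to the quinone methide (3R,4S)-6-hydroxy-3,4,5-trimethyl-3,4-dihydro-8H-isochromen-8-one F4. F4 is heated with Mannich base 20 in 1,4-dioxane. Its C7, the central carbon of the vinylogous acid O6–C6=C7–C8=O, should add to ortho-quinone methide 21 in a Michael addition to give 28 directly.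

Step 9 (ortho-quinone methide coupling). Thermal extrusion of dimethylamine may be slow. Oligomerization of the quinone methide, or its recapture by the amine, may then outrun C-alkylation by the acyl-deactivated C-3 of 8, and the amine may open the pyranone. The fallback forms the CH2 link by reductive Knoevenagel alkylation; it sets out from 17 and 8 and returns at 22. Rieche formylation of 17 (Cl2CHOCH3, TiCl4, CH2Cl2, 0 °C) at its only free ring position gives (3R,4S)-6,8-dihydroxy-3,4,5-trimethyl-1-oxoisochromane-7-carbaldehyde F5. F5, pyranone 8 and diethyl 2,6-dimethyl-1,4-dihydropyridine-3,5-dicarboxylate are stirred with catalytic L-proline (CH2Cl2/EtOH, 23 °C). The Knoevenagel adduct (7R,8R)-3-{[(3R,4S)-6,8-dihydroxy-3,4,5-trimethyl-1-oxoisochroman-7-yl]methylidene}-7,8-dimethyl-7,8-dihydro-2H,5H-pyrano[4,3-b]pyran-2,4,5(3H)-trione F6 is not isolated and is reduced in the flask by hydride transfer from the dihydropyridine to give 22.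

**Further compounds**

F1 | step 11 | 7,7'-methylenebis[(3R,4S)-6,8-dihydroxy-3,4,5-trimethylisochroman-1-one] | C(c1c(O)c(C)c2c(c1O)C(=O)O[C@H](C)[C@H]2C)c1c(O)c(C)c2c(c1O)C(=O)O[C@H](C)[C@H]2C
F2 | step 12 | (3R,4S)-3,4,5-trimethyl-6,8-bis(triisopropylsilyloxy)isochroman-1-ol | c1c(O[Si](C(C)C)(C(C)C)C(C)C)c(C)c2c(c1O[Si](C(C)C)(C(C)C)C(C)C)C(O)O[C@H](C)[C@H]2C
F3 | step 12 | (3R,4S)-3,4,5-trimethylisochromane-1,6,8-triol | c1c(O)c(C)c2c(c1O)C(O)O[C@H](C)[C@H]2C
F4 | step 12 | (3R,4S)-6-hydroxy-3,4,5-trimethyl-3,4-dihydro-8H-isochromen-8-one | CC1=C2C(=CO[C@H](C)[C@H]2C)C(=O)C=C1O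
F5 | step 9 | (3R,4S)-6,8-dihydroxy-3,4,5-trimethyl-1-oxoisochromane-7-carbaldehyde | O=Cc1c(O)c(C)c2c(c1O)C(=O)O[C@H](C)[C@H]2C
F6 | step 9 | (7R,8R)-3-{[(3R,4S)-6,8-dihydroxy-3,4,5-trimethyl-1-oxoisochroman-7-yl]methylidene}-7,8-dimethyl-7,8-dihydro-2H,5H-pyrano[4,3-b]pyran-2,4,5(3H)-trione | O=C1OC2=C(C(=O)C1=Cc1c(O)c(C)c3c(c1O)C(=O)O[C@H](C)[C@H]3C)C(=O)O[C@H](C)[C@H]2C
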